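**Retrosynthetic overview**

1. Locants used throughout: C1 quaternary fusion carbon (CH3), C2/C3 ring A methylenes, C4 isopropyl carbinol, C5 fusion CH, C6 acyloxy carbon, C7 CH2, C8(CH3)=C9, C10 CH2; ring A = C1–C5 (five-membered), ring B = C1, C5–C10 (seven-membered).
2. The C6–O ester bond is cut last (diol 17 + silyl-protected p-coumaric acid 20); C4–OH, C5–H and C6–OH go back through ketol 16, epoxy ketone 15 and enone 12 to dienone 10, each centre being relayed from C1.
3. The strategy rests on the C8(CH3)=C9 unit of ring B, held between the methylenes C7 and C10: it is a masked propyne, and C10 can be stored as the cyclopropane CH2 on the C1–C5 bond, so ring B is cut at C7–C8 and C9–C10 into vinylcyclopropyl ketone 7 and 1-(trimethylsilyl)propyne 8.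
4. Ketone 7 comes from 3-methylcyclopent-2-en-1-one by iodination, CBS reduction, vinylation, hydroxyl-directed cyclopropanation and oxidation.
5. Ring order: ring A is bought, the cyclopropane on C1–C5 is added second (it fixes C1), ring B is closed third by the (5+2) cycloaddition.

Key step: step 6

Remark: alcohol 11 is drawn as the C4 epimer expected to predominate; either epimer serves, because step 9 makes C4 trigonal.

**Route**

Step 1
Reactants: 1 3-methylcyclopent-2-en-1-one
Product: 2 2-iodo-3-methylcyclopent-2-en-1-one
Conditions: I2, pyridine, CH2Cl2, 0 °C to rt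
Reagents that add atoms: iodine, [I][I]
Why: α-Iodination of an enone (pyridine conjugate addition, iodination of the enolate, elimination) puts the halogen on the carbon that becomes C5 and creates no stereocenter.

Step 2
Reactants: 2 2-iodo-3-methylcyclopent-2-en-1-one
Product: 3 (R)-2-iodo-3-methylcyclopent-2-en-1-ol
Conditions: (S)-Me-CBS oxazaborolidine (10 mol%), BH3·SMe2, THF, −20 °C; MeOH quench
Reagents that add atoms: none
Why: Corey–Bakshi–Shibata reduction in which the iodoalkene arm acts as the large group, so that by the usual model the (S)-catalyst should give the (R)-carbinol, the temporary stereocenter from which C1 is later set.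

Step 3
Reactants: 3 (R)-2-iodo-3-methylcyclopent-2-en-1-ol; 4 tributyl(vinyl)stannane
Product: 5 (R)-2-ethenyl-3-methylcyclopent-2-en-1-ol
Conditions: PdCl2(MeCN)2 (5 mol%), DMF, rt
Reagents that add atoms: none
Why: Stille coupling of an alkenyl iodide with a vinylstannane tolerates the free allylic alcohol, leaves the carbinol stereocenter untouched and brings in the future C6=C7.

Step 4
Reactants: 5 (R)-2-ethenyl-3-methylcyclopent-2-en-1-ol
Product: 6 (1R,2R,5R)-1-ethenyl-5-methylbicyclo[3.1.0]hexan-2-ol
Conditions: Et2Zn (2 equiv), CH2I2 (2 equiv), CH2Cl2, −20 to 0 °C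
Reagents that add atoms: diiodomethane, ICI
Why: Hydroxyl-directed Simmons–Smith cyclopropanation (Furukawa variant), in which the zinc alkoxide delivers CH2 to the electron-rich tetrasubstituted ring alkene on the face of the oxygen in preference to the more remote vinyl group, so that both cyclopropane carbons (the future C1 and C5) are set cis to the hydroxyl.

Step 5
Reactants: 6 (1R,2R,5R)-1-ethenyl-5-methylbicyclo[3.1.0]hexan-2-ol
Product: 7 (1R,5R)-1-ethenyl-5-methylbicyclo[3.1.0]hexan-2-one
Conditions: Dess–Martin periodinane, NaHCO3, CH2Cl2, 0 °C to rt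
Reagents that add atoms: none
Why: Dess–Martin oxidation under bicarbonate buffer converts the acid-sensitive cyclopropylcarbinol into the ketone without touching the vinylcyclopropane, and the carbinol stereocenter is given up once it has fixed C1.

Step 6
Reactants: 7 (1R,5R)-1-ethenyl-5-methylbicyclo[3.1.0]hexan-2-one; 8 1-(trimethylsilyl)propyne
Product: 9 (1R)-C9-silylated dienone (C4 ketone, C5=C6, C8(CH3)=C9(SiMe3)); systematic name (3aR)-3a,6-dimethyl-5-(trimethylsilyl)-3,3a,4,7-tetrahydroazulen-1(2H)-one
Conditions: [Rh(CO)2Cl]2 (5 mol%), 8 (4 equiv), ClCH2CH2Cl, 80 °C, sealed tube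
Reagents that add atoms: none
Why: Monovalent rhodium binds the C6=C7 vinyl group and inserts into the strained C5–C10 bond, giving a trivalent rhodium metallacycle with a σ-bond to C10 and a π-allyl over C5–C6–C7; the alkyne then inserts at C7 (C7–C8 bond) and reductive elimination joins C9 to C10. The closest known reaction type is the rhodium-catalysed intermolecular (5+2) cycloaddition of vinylcyclopropanes with alkynes; a ring-fused, acyl-substituted cyclopropane and an internal silylalkyne have not been tried together in it. Ring B is therefore closed not end to end but by growth of the rhodacycle by two carbons and its collapse in a C(sp2)–C(sp3) reductive elimination, driven by release of cyclopropane strain and by conjugation of the new C5=C6 bond with the C4 ketone. No stereocenter is formed; C1 keeps all four bonds and carries the configuration set in step 4 into the bicycle. Two selectivities are needed: cleavage of C5–C10 and not of the fusion bond C5–C1, secured because insertion there would place rhodium on quaternary C1, and alkyne orientation, secured because the trimethylsilyl group avoids the carbon that forms the first bond and ends on the rhodium-bound carbon, so that methyl lands on C8 and removable silicon on C9. Quaternary C1 bears no hydrogen, so the rhodacycle cannot leak away by β-hydride elimination.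

Step 7
Reactants: 9 (1R)-C9-silylated dienone
Product: 10 (1R)-dienone (C4 ketone, C5=C6, C8(CH3)=C9H); systematic name (3aR)-3a,6-dimethyl-3,3a,4,7-tetrahydroazulen-1(2H)-one
Conditions: CF3CO2H, CH2Cl2, 0 °C; aq. NaHCO3
Reagents that add atoms: none
Why: Electrophilic ipso-protodesilylation of a vinylsilane, in which protonation at C9 gives the tertiary β-silyl cation at C8 and loss of silicon restores the C8=C9 bond in place, run cold and briefly so that the skipped diene does not drift into conjugation; no stereocenter is formed.

Step 8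
Reactants: 10 (1R)-dienone
Product: 11 (1R,4R)-tertiary allylic alcohol (C4(OH)(iPr), C5=C6, C8=C9)
Conditions: iPrMgCl, CeCl3 (anhydrous), THF, −78 to 0 °C
Reagents that add atoms: isopropylmagnesium chloride, CC(C)[Mg]Cl
Why: Organocerium 1,2-addition, chosen because the weakly basic cerium reagent adds to the hindered enone carbonyl without deprotonating the doubly allylic C7 or transferring β-hydride; the new C4 centre, expected mainly with isopropyl anti to the angular methyl, is erased in step 9.

Step 9
Reactants: 11 (1R,4R)-tertiary allylic alcohol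
Product: 12 (1R)-4-en-6-one (C4(iPr)=C5, C6 ketone, C8=C9)
Conditions: [C5H5NH][CrO3Cl] (pyridinium chlorochromate), 4 Å MS, CH2Cl2, rt
Reagents that add atoms: pyridinium chlorochromate (source of the C6 oxygen), [O-][Cr](=O)(=O)Cl.c1cc[nH+]cc1
Why: Babler–Dauben oxidative transposition, in which the chromate ester of the tertiary allylic alcohol shifts from C4 to C6 and is oxidised there, giving the C6 ketone conjugated with the new tetrasubstituted C4=C5 bond; no stereocenter is formed.

Step 10
Reactants: 12 (1R)-4-en-6-one
Product: 13 (1R,6R)-4-en-6-ol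
Conditions: NaBH4, CeCl3·7H2O, MeOH, −78 to −40 °C
Reagents that add atoms: none
Why: Luche 1,2-reduction, in which hydride should reach C6 from the face opposite the pseudoaxial angular methyl on C1, setting the 6R alcohol with its hydroxyl cis to that methyl.

Step 11
Reactants: 13 (1R,6R)-4-en-6-ol
Product: 14 (1R,4R,5S,6R)-4,5-epoxy-6-ol
Conditions: VO(acac)2 (5 mol%), tBuOOH (1.2 equiv), CH2Cl2, 0 °C
Reagents that add atoms: tert-butyl hydroperoxide, CC(C)(C)OO
Why: Hydroxyl-directed vanadium-catalysed epoxidation of an allylic alcohol, in which the C6 vanadate ester hands the oxygen to C4=C5 on its own face, and faster than to the homoallylic C8=C9 bond, so that C4–O and C5–O are set cis to the C1 methyl.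

Step 12
Reactants: 14 (1R,4R,5S,6R)-4,5-epoxy-6-ol
Product: 15 (1R,4R,5R)-4,5-epoxy-6-one
Conditions: Dess–Martin periodinane, NaHCO3, CH2Cl2, 0 °C to rt
Reagents that add atoms: none
Why: Dess–Martin oxidation of the secondary alcohol under buffered, non-basic conditions gives the α,β-epoxy ketone without opening the epoxide or moving the β,γ-alkene, and C4 and C5 are untouched.

Step 13
Reactants: 15 (1R,4R,5R)-4,5-epoxy-6-one
Product: 16 (1R,4R,5R)-4-hydroxy-6-one (trans-fused ketol)
Conditions: SmI2 (2.5 equiv), THF/MeOH, −78 °C
Reagents that add atoms: none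
Why: Samarium diiodide reductive opening of an α,β-epoxy ketone, in which two electrons cleave only the C5–O bond next to the carbonyl, the C4 alkoxide keeps its configuration, and the samarium enolate should be protonated at C5 on the face away from the angular methyl and the samarium-bound C4 oxygen, giving the trans-fused ketol that is also expected to be the more stable C5 epimer (isopropyl cis to H5, hydroxyl hydrogen-bonded to the ketone).

Step 14
Reactants: 16 (1R,4R,5R)-4-hydroxy-6-one
Product: 17 (1R,4R,5S,6S)-4,6-diol (jaeschkeanadiol); systematic name (3R,3aS,4S,8aR)-6,8a-dimethyl-3-(propan-2-yl)-1,2,3,3a,4,5,8,8a-octahydroazulene-3,4-diol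
Conditions: Me4NBH(OAc)3, MeCN/AcOH (1:1), −30 to 0 °C
Reagents that add atoms: none
Why: Evans–Saksena hydroxyl-directed reduction, in which the C4 alcohol exchanges onto boron and delivers hydride to C6 from its own side, giving the 1,3-anti diol with the C6 hydroxyl cis to H5 (6S).

Step 15
Reactants: 18 p-coumaric acid
Product: 20 (E)-3-[4-(tert-butyldimethylsilyloxy)phenyl]prop-2-enoic acid, via silyl ester 19 (not isolated)
Conditions: TBSCl (2.2 equiv), imidazole, DMF, rt; then AcOH/THF/H2O, rt
Reagents that add atoms: tert-butyldimethylsilyl chloride, CC(C)(C)[Si](C)(C)Cl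
Why: Silylation of both acidic groups followed by selective hydrolysis of the labile silyl ester (protecting-group chemistry) leaves the phenol masked and the acid free, with the E alkene unchanged.

Step 16
Reactants: 17 (1R,4R,5S,6S)-4,6-diol; 20 (E)-3-[4-(tert-butyldimethylsilyloxy)phenyl]prop-2-enoic acid
Product: 22 (1R,4R,5S,6S)-6-O-[(E)-4-(tert-butyldimethylsilyloxy)cinnamoyl] diol, via mixed anhydride 21 (not isolated)
Conditions: 2,4,6-Cl3C6H2COCl, Et3N, THF, rt; then 17, DMAP, toluene, rt to 40 °C
Reagents that add atoms: none
Why: Yamaguchi esterification, in which DMAP transfers the cinnamoyl group from the mixed anhydride to the secondary C6 alcohol only, the tertiary C4 alcohol being too hindered to react, with retention at C6.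

Step 17
Reactants: 22 (1R,4R,5S,6S)-6-O-[(E)-4-(tert-butyldimethylsilyloxy)cinnamoyl] diol
Product: 23 target, [(3R,3aS,4S,8aR)-3-hydroxy-6,8a-dimethyl-3-(propan-2-yl)-1,2,3,3a,4,5,8,8a-octahydroazulen-4-yl] (E)-3-(4-hydroxyphenyl)prop-2-enoate
Conditions: Bu4NF, AcOH, THF, 0 °C
Reagents that add atoms: none
Why: Fluoride cleavage of the aryl silyl ether buffered with acetic acid, so that the phenoxide is protonated at once and neither the cinnamate ester nor the tertiary alcohol is touched.

**Compound list**

1 | 3-methylcyclopent-2-en-1-one | CC1=CC(=O)CC1 | starting material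
2 | 2-iodo-3-methylcyclopent-2-en-1-one | CC1=C(I)C(=O)CC1 | intermediate
3 | (R)-2-iodo-3-methylcyclopent-2-en-1-ol | O[C@@H]1CCC(C)=C1I | intermediate
4 | tributyl(vinyl)stannane | C=C[Sn](CCCC)(CCCC)CCCC | starting material
5 | (R)-2-ethenyl-3-methylcyclopent-2-en-1-ol | O[C@@H]1CCC(C)=C1C=C | intermediate
6 | (1R,2R,5R)-1-ethenyl-5-methylbicyclo[3.1.0]hexan-2-ol | C=C[C@]12C[C@@]1(C)CC[C@H]2O | intermediate
7 | (1R,5R)-1-ethenyl-5-methylbicyclo[3.1.0]hexan-2-one | C=C[C@]12C[C@@]1(C)CCC2=O | intermediate
8 | 1-(trimethylsilyl)propyne | CC#C[Si](C)(C)C | starting material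
9 | (3aR)-3a,6-dimethyl-5-(trimethylsilyl)-3,3a,4,7-tetrahydroazulen-1(2H)-one (route locants: 1R; C4 ketone, C5=C6, C8=C9–Si) | CC1=C([Si](C)(C)C)C[C@@]2(C)CCC(=O)C2=CC1 | intermediate
10 | (3aR)-3a,6-dimethyl-3,3a,4,7-tetrahydroazulen-1(2H)-one (route locants: 1R; C4 ketone, C5=C6, C8=C9) | CC1=CC[C@@]2(C)CCC(=O)C2=CC1 | intermediate
11 | (1R,4R)-tertiary allylic alcohol: C4(OH)(iPr), C5=C6, C8=C9 (route locants) | CC1=CC[C@@]2(C)CC[C@@](O)(C(C)C)C2=CC1 | intermediate
12 | (1R)-4-en-6-one: C4(iPr)=C5, C6 ketone, C8=C9 (route locants) | CC1=CC[C@@]2(C)CCC(C(C)C)=C2C(=O)C1 | intermediate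
13 | (1R,6R)-4-en-6-ol (route locants) | CC1=CC[C@@]2(C)CCC(C(C)C)=C2[C@H](O)C1 | intermediate
14 | (1R,4R,5S,6R)-4,5-epoxy-6-ol (route locants) | CC1=CC[C@@]2(C)CC[C@]3(C(C)C)O[C@]23[C@H](O)C1 | intermediate
15 | (1R,4R,5R)-4,5-epoxy-6-one (route locants) | CC1=CC[C@@]2(C)CC[C@]3(C(C)C)O[C@]23C(=O)C1 | intermediate
16 | (1R,4R,5R)-4-hydroxy-6-one, trans-fused (route locants) | CC1=CC[C@@]2(C)CC[C@@](O)(C(C)C)[C@@H]2C(=O)C1 | intermediate
17 | (3R,3aS,4S,8aR)-6,8a-dimethyl-3-(propan-2-yl)-1,2,3,3a,4,5,8,8a-octahydroazulene-3,4-diol (route locants: 1R,4R,5S,6S) | CC1=CC[C@@]2(C)CC[C@@](O)(C(C)C)[C@@H]2[C@@H](O)C1 | intermediate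
18 | p-coumaric acid | O=C(O)/C=C/c1ccc(O)cc1 | starting material
19 | tert-butyldimethylsilyl (E)-3-[4-(tert-butyldimethylsilyloxy)phenyl]prop-2-enoate | CC(C)(C)[Si](C)(C)OC(=O)/C=C/c1ccc(O[Si](C)(C)C(C)(C)C)cc1 | intermediate
20 | (E)-3-[4-(tert-butyldimethylsilyloxy)phenyl]prop-2-enoic acid | OC(=O)/C=C/c1ccc(O[Si](C)(C)C(C)(C)C)cc1 | intermediate
21 | (E)-3-[4-(tert-butyldimethylsilyloxy)phenyl]prop-2-enoic 2,4,6-trichlorobenzoic anhydride | O=C(/C=C/c1ccc(O[Si](C)(C)C(C)(C)C)cc1)OC(=O)c1c(Cl)cc(Cl)cc1Cl | intermediate
22 | (1R,4R,5S,6S)-6-O-[(E)-4-(tert-butyldimethylsilyloxy)cinnamoyl] diol (route locants) | CC1=CC[C@@]2(C)CC[C@@](O)(C(C)C)[C@@H]2[C@@H](OC(=O)/C=C/c2ccc(O[Si](C)(C)C(C)(C)C)cc2)C1 | intermediate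
23 | [(3R,3aS,4S,8aR)-3-hydroxy-6,8a-dimethyl-3-(propan-2-yl)-1,2,3,3a,4,5,8,8a-octahydroazulen-4-yl] (E)-3-(4-hydroxyphenyl)prop-2-enoate | CC1=CC[C@@]2(C)CC[C@@](O)(C(C)C)[C@@H]2[C@@H](OC(=O)/C=C/c2ccc(O)cc2)C1 | target

**Step count and risks**

Total step count: 17. Longest linear sequence: 16 (steps 1–14, 16 and 17; step 15 is a one-step side branch).

Steps most likely to fail:

1. Step 6. The oxidative addition may be slow or misdirected, because the C1 methyl is cis to the vinyl group and crowds the rotamer needed for C5–C10 cleavage, and the acyl group makes the cyclopropane electron-poor. Insertion of the internal silylalkyne may be too slow to compete with rhodium-mediated isomerisation of 7, overheating may start a thermal homodienyl hydrogen shift from the cis methyl, and the alkyne may insert in the reverse orientation. The fallback removes the acyl group from the cycloaddition partner. It sets out from alcohol 6, which is silylated (TBSCl, imidazole, DMF) to silyl ether F1, an alkyl-substituted vinylcyclopropane of the kind for which the rhodium-catalysed reaction with alkynes is established. Cycloaddition of F1 with 8 under [Rh(CO)2Cl]2 in ClCH2CH2Cl should give cycloadduct F2. Bu4NF then frees allylic alcohol F3, and MnO2 in CH2Cl2 oxidises it to dienone 9, where the route is rejoined.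

2. Step 13. Protonation of the samarium enolate may occur on the wrong face of C5 and give the cis-fused ketol. A later correction with base is barred, because base would open the way to retro-aldol cleavage of ring A and to migration of the β,γ-alkene into conjugation. The fallback replaces enolate protonation by hydrogen-atom transfer. It sets out from epoxy alcohol 14, which is treated with Cp2TiCl (trivalent titanium, made from Cp2TiCl2 and zinc dust) and 1,4-cyclohexadiene in THF. Homolysis of the C5–O bond gives the tertiary C5 radical, which should take its hydrogen on the face away from the two titanium-bound oxygens, giving 6-epi-diol F4. Dess–Martin oxidation of its only secondary alcohol then gives ketol 16, where the route is rejoined.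

3. Step 10. Hydride may enter from the wrong face, because the methyl on C1 is only 1,3-related to C6 and competes with the ring B methylene C10 on the other face; the wrong alcohol would send C4, C5 and C6 into the wrong series. The fallback corrects the centre by inversion instead of relying on substrate control. It sets out from enone 12: the reduction product, 6S alcohol F5, is submitted to Mitsunobu inversion (4-nitrobenzoic acid, PPh3, diisopropyl azodicarboxylate, THF) to give inverted ester F6. Methanolysis (K2CO3, MeOH) then gives 6R alcohol 13, where the route is rejoined.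

**Further compounds**

F1 | step 6 | tert-butyldimethylsilyl ether of (1R,2R,5R)-1-ethenyl-5-methylbicyclo[3.1.0]hexan-2-ol | C=C[C@]12C[C@@]1(C)CC[C@H]2O[Si](C)(C)C(C)(C)C
F2 | step 6 | (1R,4R)-4-(tert-butyldimethylsilyloxy)-9-(trimethylsilyl)-5,8-diene cycloadduct (route locants) | CC1=C([Si](C)(C)C)C[C@@]2(C)CC[C@@H](O[Si](C)(C)C(C)(C)C)C2=CC1
F3 | step 6 | (1R,4R)-9-(trimethylsilyl)-5,8-dien-4-ol (route locants) | CC1=C([Si](C)(C)C)C[C@@]2(C)CC[C@@H](O)C2=CC1
F4 | step 13 | (1R,4R,5S,6R)-4,6-diol, the C6 epimer of 17 (route locants) | CC1=CC[C@@]2(C)CC[C@@](O)(C(C)C)[C@@H]2[C@H](O)C1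
F5 | step 10 | (1R,6S)-4-en-6-ol, the C6 epimer of 13 (route locants) | CC1=CC[C@@]2(C)CCC(C(C)C)=C2[C@@H](O)C1
F6 | step 10 | (1R,6R)-4-en-6-yl 4-nitrobenzoate (route locants) | CC1=CC[C@@]2(C)CCC(C(C)C)=C2[C@H](OC(=O)c2ccc(cc2)[N+](=O)[O-])C1
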